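**Retrosynthetic overview**
1. Target 19 ⇐ 18 by global O‑debenzylation.
2. 18 ⇐ γ‑lactone 11 (C2, C3, C3a, C7a) + dienoic acid 14 (C4–C7 and the styryl arm): one‑flask C‑acylation, vinylogous Dieckmann aromatisation (benzene ring A, lactone opened) and acid‑mediated trans cycloetherification (dihydrofuran ring).
3. 11 ⇐ anti homoallylic alcohol 7 (hydroboration, oxidative lactonisation); 7 ⇐ aldehyde 5 + (E)‑cinnamyl boronate 4 by chiral phosphoric acid allylboration, which fixes C3.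
4. 4 ⇐ styrene 2 (from aldehyde 1) + allyl boronate 3 by cross‑metathesis; 14 ⇐ 5 + methyl 3‑methylbut‑2‑enoate 12 by vinylogous aldol and ring opening.
5. Ring order: temporary γ‑lactone (step 5), then benzene ring A and the dihydrofuran ring together (step 7); all other arenes are bought.

Assumption: the target SMILES is read as the 2,3‑trans (2S,3S) isomer (benzofuran numbering), and benzyl ethers 1 and 5 are taken as commercial.

**Step 1**
Reactants: 1 3,5-bis(benzyloxy)benzaldehyde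
Product: 2 1,3-bis(benzyloxy)-5-ethenylbenzene
Conditions: Ph3PCH3Br, KOt-Bu, THF, 0 to 25 °C
Reagents that add atoms: methyltriphenylphosphonium bromide, C[P+](c1ccccc1)(c1ccccc1)c1ccccc1.[Br-]
Why: Wittig methylenation of an aryl aldehyde with the non-stabilised ylide is reliable, benzyl ethers are inert, and no stereocenter is formed.

**Step 2**
Reactants: 2 1,3-bis(benzyloxy)-5-ethenylbenzene, 3 2-allyl-4,4,5,5-tetramethyl-1,3,2-dioxaborolane
Product: 4 2-[(2E)-3-[3,5-bis(benzyloxy)phenyl]prop-2-en-1-yl]-4,4,5,5-tetramethyl-1,3,2-dioxaborolane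
Conditions: RuCl2(=CHPh)(PCy3)(H2IMes) (second-generation Grubbs catalyst, 3 mol %), 3 (3 equiv), CH2Cl2, 40 °C
Reagents that add atoms: none
Why: Olefin cross-metathesis of a styrene with pinacol allylboronate gives the conjugated (E)-γ-aryl allylboronate with loss of ethene; no stereocenter is formed, but the E geometry is what makes step 3 anti-selective.

**Step 3**
Reactants: 4 2-[(2E)-3-[3,5-bis(benzyloxy)phenyl]prop-2-en-1-yl]-4,4,5,5-tetramethyl-1,3,2-dioxaborolane, 5 4-(benzyloxy)-3-methoxybenzaldehyde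
Product: 7 (1S,2R)-1-[4-(benzyloxy)-3-methoxyphenyl]-2-[3,5-bis(benzyloxy)phenyl]but-3-en-1-ol, via pinacol borate ester 6 (not isolated)
Conditions: (S)-TRIP [(S)-3,3'-bis(2,4,6-triisopropylphenyl)-1,1'-binaphthyl-2,2'-diyl hydrogen phosphate] (5 mol %), 4 Å molecular sieves, toluene, −30 to 0 °C; then H2O
Reagents that add atoms: none
Why: Chiral phosphoric acid-catalysed allylboration runs through a closed chair transition state, so the E boronate gives the anti adduct, and the (S)-catalyst (antipode of the one that gives R carbinols by Re-face attack) directs Si-face attack, which sets the future C3 as well as the carbinol centre.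

**Step 4**
Reactants: 7 (1S,2R)-1-[4-(benzyloxy)-3-methoxyphenyl]-2-[3,5-bis(benzyloxy)phenyl]but-3-en-1-ol
Product: 9 (1S,2R)-1-[4-(benzyloxy)-3-methoxyphenyl]-2-[3,5-bis(benzyloxy)phenyl]butane-1,4-diol, via bis-boryl adduct 8 (not isolated)
Conditions: 9-BBN-H (2.5 equiv), THF, 0 to 25 °C; then NaOH, H2O2, H2O, 0 to 25 °C
Reagents that add atoms: hydrogen peroxide, OO
Why: Anti-Markovnikov hydroboration–oxidation of the only alkene present gives the primary alcohol, and neither stereocenter is touched.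

**Step 5**
Reactants: 9 (1S,2R)-1-[4-(benzyloxy)-3-methoxyphenyl]-2-[3,5-bis(benzyloxy)phenyl]butane-1,4-diol
Product: 11 (4R,5S)-5-[4-(benzyloxy)-3-methoxyphenyl]-4-[3,5-bis(benzyloxy)phenyl]oxolan-2-one, via lactol 10 (not isolated)
Conditions: TEMPO (20 mol %), PhI(OAc)2 (2.5 equiv), CH2Cl2, 25 °C
Reagents that add atoms: none
Why: Oxoammonium (TEMPO/PhI(OAc)2) oxidation takes the primary alcohol first, the hydroxy aldehyde closes to the lactol and is oxidised on to the γ-lactone; the anti diol gives the trans lactone with both centres unchanged.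

**Step 6**
Reactants: 12 methyl 3-methylbut-2-enoate, 5 4-(benzyloxy)-3-methoxybenzaldehyde
Product: 14 (2Z,4E)-5-[4-(benzyloxy)-3-methoxyphenyl]-3-methylpenta-2,4-dienoic acid, via dihydropyranone 13 (not isolated)
Conditions: LiN(i-Pr)2, THF, −78 °C; 5, −78 to 25 °C; KOt-Bu, 25 °C; then aq. HCl
Reagents that add atoms: none
Why: Vinylogous aldol addition of the senecioate dienolate (the γ-adduct is trapped as the δ-lactone on warming) followed by E1cB ring opening gives the (2Z,4E)-dienoic acid; no stereocenter remains.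

**Step 7 (key step)**
Reactants: 11 (4R,5S)-5-[4-(benzyloxy)-3-methoxyphenyl]-4-[3,5-bis(benzyloxy)phenyl]oxolan-2-one, 14 (2Z,4E)-5-[4-(benzyloxy)-3-methoxyphenyl]-3-methylpenta-2,4-dienoic acid
Product: 18 (2S,3S)-2-[4-(benzyloxy)-3-methoxyphenyl]-3-[3,5-bis(benzyloxy)phenyl]-6-[(E)-2-[4-(benzyloxy)-3-methoxyphenyl]ethenyl]-2,3-dihydro-1-benzofuran-4-ol, via acyl imidazole 15 (not isolated), via acyl lactone 16 (not isolated), via resorcinol carbinol 17 (not isolated)
Conditions: 14, 1,1'-carbonyldiimidazole, THF, 25 °C; added to 11 + LiN(SiMe3)2 (3.3 equiv), THF, −78 to 0 °C; KOt-Bu (3 equiv), t-BuOH, 65 °C; evaporate; CF3CO2H (10 equiv), CH2Cl2, 0 to 25 °C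
Reagents that add atoms: none
Why: Proposed new method: the lithium enolate of 11 is C-acylated by 15 (Claisen-type acylation with an acyl imidazole) to give 16; under KOt-Bu/t-BuOH the vinylogous enolate at the 3-methyl group attacks the lactone carbonyl (vinylogous Dieckmann condensation, closest precedent the base-mediated aldol/Claisen aromatisation of polyketide-type polycarbonyl chains to resorcinols), the tetrahedral intermediate expels the benzylic alkoxide and the enedione tautomerises to resorcinol 17 (benzene ring A); CF3CO2H then ionises the 4-benzyloxy-3-methoxybenzylic alcohol and one of the two equivalent flanking phenols closes the dihydrofuran (SN1 cycloetherification) trans to the untouched C3 centre, giving (2S,3S); the 2Z geometry of 14 does not matter because the dienolate rotates freely.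

**Step 8**
Reactants: 18 (2S,3S)-2-[4-(benzyloxy)-3-methoxyphenyl]-3-[3,5-bis(benzyloxy)phenyl]-6-[(E)-2-[4-(benzyloxy)-3-methoxyphenyl]ethenyl]-2,3-dihydro-1-benzofuran-4-ol
Product: 19 Bisisorhapontigenin B, (2S,3S)-3-(3,5-dihydroxyphenyl)-2-(4-hydroxy-3-methoxyphenyl)-6-[(E)-2-(4-hydroxy-3-methoxyphenyl)ethenyl]-2,3-dihydro-1-benzofuran-4-ol
Conditions: BCl3 (10 equiv), C6HMe5 (15 equiv), CH2Cl2, −78 °C; then H2O
Reagents that add atoms: none
Why: Lewis acid debenzylation with pentamethylbenzene as a non-basic benzyl-cation scavenger cleaves aryl benzyl ethers at −78 °C while sparing the stilbene and the aryl methyl ethers; any reversible opening at C2 recloses to the trans isomer and C3 is untouched.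

**Compound list**
1 | 3,5-bis(benzyloxy)benzaldehyde | O=Cc1cc(OCc2ccccc2)cc(OCc2ccccc2)c1 | starting material
2 | 1,3-bis(benzyloxy)-5-ethenylbenzene | C=Cc1cc(OCc2ccccc2)cc(OCc2ccccc2)c1 | intermediate
3 | 2-allyl-4,4,5,5-tetramethyl-1,3,2-dioxaborolane (allylboronic acid pinacol ester) | C=CCB1OC(C)(C)C(C)(C)O1 | starting material
4 | 2-[(2E)-3-[3,5-bis(benzyloxy)phenyl]prop-2-en-1-yl]-4,4,5,5-tetramethyl-1,3,2-dioxaborolane | CC1(C)OB(C/C=C/c2cc(OCc3ccccc3)cc(OCc3ccccc3)c2)OC1(C)C | intermediate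
5 | 4-(benzyloxy)-3-methoxybenzaldehyde (O-benzylvanillin) | COc1cc(C=O)ccc1OCc1ccccc1 | starting material
6 | pinacol borate ester of 7: 2-{[(1S,2R)-1-[4-(benzyloxy)-3-methoxyphenyl]-2-[3,5-bis(benzyloxy)phenyl]but-3-en-1-yl]oxy}-4,4,5,5-tetramethyl-1,3,2-dioxaborolane | C=C[C@H](c1cc(OCc2ccccc2)cc(OCc2ccccc2)c1)[C@H](OB1OC(C)(C)C(C)(C)O1)c1ccc(OCc2ccccc2)c(OC)c1 | intermediate
7 | (1S,2R)-1-[4-(benzyloxy)-3-methoxyphenyl]-2-[3,5-bis(benzyloxy)phenyl]but-3-en-1-ol (anti) | C=C[C@H](c1cc(OCc2ccccc2)cc(OCc2ccccc2)c1)[C@H](O)c1ccc(OCc2ccccc2)c(OC)c1 | intermediate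
8 | bis-boryl adduct: 9-[(3R,4S)-4-[4-(benzyloxy)-3-methoxyphenyl]-3-[3,5-bis(benzyloxy)phenyl]-4-(9-borabicyclo[3.3.1]nonan-9-yloxy)butyl]-9-borabicyclo[3.3.1]nonane | C(C[C@H](c1cc(OCc2ccccc2)cc(OCc2ccccc2)c1)[C@H](OB1C2CCCC1CCC2)c1ccc(OCc2ccccc2)c(OC)c1)B1C2CCCC1CCC2 | intermediate
9 | (1S,2R)-1-[4-(benzyloxy)-3-methoxyphenyl]-2-[3,5-bis(benzyloxy)phenyl]butane-1,4-diol | OCC[C@H](c1cc(OCc2ccccc2)cc(OCc2ccccc2)c1)[C@H](O)c1ccc(OCc2ccccc2)c(OC)c1 | intermediate
10 | lactol: (4R,5S)-5-[4-(benzyloxy)-3-methoxyphenyl]-4-[3,5-bis(benzyloxy)phenyl]oxolan-2-ol (both anomers) | OC1C[C@H](c2cc(OCc3ccccc3)cc(OCc3ccccc3)c2)[C@@H](c2ccc(OCc3ccccc3)c(OC)c2)O1 | intermediate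
11 | (4R,5S)-5-[4-(benzyloxy)-3-methoxyphenyl]-4-[3,5-bis(benzyloxy)phenyl]oxolan-2-one (trans γ-lactone) | O=C1C[C@H](c2cc(OCc3ccccc3)cc(OCc3ccccc3)c2)[C@@H](c2ccc(OCc3ccccc3)c(OC)c2)O1 | intermediate
12 | methyl 3-methylbut-2-enoate | COC(=O)C=C(C)C | starting material
13 | 6-[4-(benzyloxy)-3-methoxyphenyl]-4-methyl-5,6-dihydro-2H-pyran-2-one (racemic) | CC1=CC(=O)OC(c2ccc(OCc3ccccc3)c(OC)c2)C1 | intermediate
14 | (2Z,4E)-5-[4-(benzyloxy)-3-methoxyphenyl]-3-methylpenta-2,4-dienoic acid | OC(=O)/C=C(C)\C=C\c1ccc(OCc2ccccc2)c(OC)c1 | intermediate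
15 | (2Z,4E)-5-[4-(benzyloxy)-3-methoxyphenyl]-1-(1H-imidazol-1-yl)-3-methylpenta-2,4-dien-1-one | O=C(/C=C(C)\C=C\c1ccc(OCc2ccccc2)c(OC)c1)n1ccnc1 | intermediate
16 | (4R,5S)-5-[4-(benzyloxy)-3-methoxyphenyl]-4-[3,5-bis(benzyloxy)phenyl]-3-[(2Z,4E)-5-[4-(benzyloxy)-3-methoxyphenyl]-3-methylpenta-2,4-dienoyl]oxolan-2-one (C3 epimers and enol) | O=C1C(C(=O)/C=C(C)\C=C\c2ccc(OCc3ccccc3)c(OC)c2)[C@H](c2cc(OCc3ccccc3)cc(OCc3ccccc3)c2)[C@@H](c2ccc(OCc3ccccc3)c(OC)c2)O1 | intermediate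
17 | 2-[(1S,2S)-1-[3,5-bis(benzyloxy)phenyl]-2-[4-(benzyloxy)-3-methoxyphenyl]-2-hydroxyethyl]-5-[(E)-2-[4-(benzyloxy)-3-methoxyphenyl]ethenyl]benzene-1,3-diol | Oc1cc(/C=C/c2ccc(OCc3ccccc3)c(OC)c2)cc(O)c1[C@H](c1cc(OCc2ccccc2)cc(OCc2ccccc2)c1)[C@H](O)c1ccc(OCc2ccccc2)c(OC)c1 | intermediate
18 | (2S,3S)-2-[4-(benzyloxy)-3-methoxyphenyl]-3-[3,5-bis(benzyloxy)phenyl]-6-[(E)-2-[4-(benzyloxy)-3-methoxyphenyl]ethenyl]-2,3-dihydro-1-benzofuran-4-ol | COc1cc(/C=C/c2cc(O)c3c(c2)O[C@H](c2ccc(OCc4ccccc4)c(OC)c2)[C@H]3c2cc(OCc4ccccc4)cc(OCc4ccccc4)c2)ccc1OCc1ccccc1 | intermediate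
19 | Bisisorhapontigenin B, (2S,3S)-3-(3,5-dihydroxyphenyl)-2-(4-hydroxy-3-methoxyphenyl)-6-[(E)-2-(4-hydroxy-3-methoxyphenyl)ethenyl]-2,3-dihydro-1-benzofuran-4-ol | COc1cc(/C=C/c2cc(O)c3c(c2)O[C@H](c2ccc(O)c(OC)c2)[C@H]3c2cc(O)cc(O)c2)ccc1O | target

**Totals**
Total step count: 8.
Longest linear sequence: 7 steps (1, 2, 3, 4, 5, 7, 8); step 6 is a one-step side branch.

**Three steps most likely to fail, each with a fallback**

Step 7 (one-flask annulation). The vinylogous Dieckmann closure onto a lactone carbonyl that is partly enolised may be slow, or retro-Claisen cleavage may compete. The fallback sets out from 11 and 14 and comes back at 18. The acylation stage is quenched with aqueous NH4Cl so that acyl lactone 16 is isolated. Treatment with t-BuMe2SiOTf and Et3N in CH2Cl2 gives the bis-silyl triene F1 (silyl ketene acetal of the lactone plus silyl dienol ether of the enone). Heating F1 in toluene at 110 °C brings about a thermal 6π-electrocyclisation that forms the C7–C7a bond; loss of silanol then gives the aryl silyl ether F2. The lactone oxygen and both stereocentres are kept throughout. n-Bu4NF in THF then returns 18.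

Step 3 (asymmetric allylboration). The γ-aryl boronate with an electron-rich aldehyde may react slowly or with eroded ee. The fallback sets out from 1 and 5 and comes back at 7. Addition of CH2=CHMgBr to 1 gives the allylic alcohol F3, and PBr3 in Et2O at 0 °C converts it with allylic transposition into the cinnamyl bromide F4. A catalytic asymmetric Nozaki–Hiyama–Kishi allylation of 5 with F4 follows (CrCl2 10 mol %, chiral bis(oxazolinyl)carbazole ligand chosen for Si-face attack, Mn powder, Me3SiCl, i-Pr2NEt, THF). The (E)-allylchromium reacts through a chair transition state and gives the anti trimethylsilyl ether F5, which aqueous HCl cleaves to 7.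

Step 5 (oxidative lactonisation). The electron-rich benzylic secondary alcohol may be oxidised in competition with the primary one. The fallback sets out from 7 and comes back at 11, bypassing diol 9. An aldehyde-selective (anti-Markovnikov) Wacker oxidation of 7 (PdCl2(PhCN)2, CuCl2, AgNO2, O2, t-BuOH/MeNO2) gives lactol 10 directly, with the secondary hydroxyl already tied up in the ring. Ag2CO3 on Celite in refluxing toluene then oxidises 10 to 11. This fallback makes no new compound (F0).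

**Further compounds**
F1 | step 7 | bis-silyl triene: (4S,5S)-5-[4-(benzyloxy)-3-methoxyphenyl]-4-[3,5-bis(benzyloxy)phenyl]-2-[(tert-butyldimethylsilyl)oxy]-3-[(4E)-5-[4-(benzyloxy)-3-methoxyphenyl]-1-[(tert-butyldimethylsilyl)oxy]-3-methylidenepenta-1,4-dien-1-yl]-4,5-dihydrofuran (ring carbon and dienyl carbon cis on the enol double bond) | C=C(/C=C/c1ccc(OCc2ccccc2)c(OC)c1)/C=C(O[Si](C)(C)C(C)(C)C)\C1=C(O[Si](C)(C)C(C)(C)C)O[C@H](c2ccc(OCc3ccccc3)c(OC)c2)[C@H]1c1cc(OCc2ccccc2)cc(OCc2ccccc2)c1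
F2 | step 7 | tert-butyldimethylsilyl ether of 18 at the C4 oxygen | COc1cc(/C=C/c2cc(O[Si](C)(C)C(C)(C)C)c3c(c2)O[C@H](c2ccc(OCc4ccccc4)c(OC)c2)[C@H]3c2cc(OCc4ccccc4)cc(OCc4ccccc4)c2)ccc1OCc1ccccc1
F3 | step 3 | 1-[3,5-bis(benzyloxy)phenyl]prop-2-en-1-ol (racemic) | C=CC(O)c1cc(OCc2ccccc2)cc(OCc2ccccc2)c1
F4 | step 3 | 1,3-bis(benzyloxy)-5-[(1E)-3-bromoprop-1-en-1-yl]benzene | BrC/C=C/c1cc(OCc2ccccc2)cc(OCc2ccccc2)c1
F5 | step 3 | trimethylsilyl ether of 7: {[(1S,2R)-1-[4-(benzyloxy)-3-methoxyphenyl]-2-[3,5-bis(benzyloxy)phenyl]but-3-en-1-yl]oxy}trimethylsilane | C=C[C@H](c1cc(OCc2ccccc2)cc(OCc2ccccc2)c1)[C@H](O[Si](C)(C)C)c1ccc(OCc2ccccc2)c(OC)c1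
F0 | step 5 | none | none
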